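in all of them: starting material 0.30 M
- teal: reagent 0.37 M; run made earlier
- green: reagent 1.2 M; run made earlier
- noon: reagent 0.900 M; time 5.0 h
- spring: reagent 0.300 M; time 5.0 h

| run | time / h | single product / % | starting material / % |
|---|---|---|---|
| teal | 0.417 | 7.6 | 79.5 |
| teal | 1.00 | 14.7 | 65.5 |
| teal | 2.00 | 21.2 | 53.7 |
| teal | 5.00 | 26.3 | 37.4 |
| green | 1.33 | 40.3 | 34.3 |
| green | 2.50 | 43.4 | 18.7 |
| green | 4.00 | 38.0 | 9.9 |
| green | 5.00 | 33.3 | 7.4 |

(each reading ± 0.5 percentage points)



- which of these holds the largest part of the starting material at the end of noon (tris adduct / single product / starting material / double product)
- which of these holds the largest part of the starting material at the end of spring (tris adduct / single product / starting material / double product)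
- single product at the end of spring, in percent of the starting material charged

- In a one-step world, with starting material meeting reagent, the slope of the logarithm of the starting material fraction would fall in step with the reagent left. Counting each lost unit of starting material as one reagent spent, teal went from 1.23 equivalents at the start to 0.689 over its last stretch, a factor of 1.79. But its slope went from 0.550 h⁻¹ up to 0.417 h to 0.121 h⁻¹ after 2.00 h, a larger factor of 4.55. So I reckoned with a fast balance (a pre-equilibrium) holding back a steady share of the starting material.
- Reagent: by hand, each added equivalent should speed the decay in proportion. Green, with 4.00 equivalents, behaved nearly pseudo-first-order, and from its readings at 1.33 h and 4.00 h, counting each lost unit of starting material as one reagent spent, I got 0.144 h⁻¹. This is the held-back rate constant: decay per hour per equivalent of reagent.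
- Two flasks with equal starting material charge then differ in the logarithm of their fractions by this constant times time times their difference in reagent equivalents, the held-back share cancelling. From teal I reckoned 44.3% starting material for spring, and from green 15.2% for noon.
- Time: by hand, single product rises, then passes on. Green read 33.3% at 5.00 h, less than the 43.4% at 2.50 h.
- Starting material: by hand, it sets the equivalents, but every flask here holds 0.30 M.
- The forecast named double product for noon, on the ground “probably mostly double product”, and starting material for spring with 23% single product. It put spring's starting material at 43, against my figure above.
- Noon held 34.9% single product, the most of the four asked, with 7.72% double product and 13.3% starting material; isomer of the product stood at 33.5%. Spring held 43.2% starting material and 22.6% single product.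

    reagent → decomposition product (k = 1.60 × 10⁻⁴ h⁻¹)
    reagent + single product → double product + by-product (k = 0.110 L mol⁻¹ h⁻¹)
    single product ⇌ isomer of the product (K = 3.40, k = 0.230 h⁻¹)
    starting material + reagent → single product + by-product (k = 0.630 L mol⁻¹ h⁻¹)
    starting material ⇌ dormant form (K = 0.320, k = 0.390 h⁻¹)
    reagent + double product → tris adduct + by-product (k = 0.360 L mol⁻¹ h⁻¹)

- Spring had not come to rest at 5.0 h. With 56% of its reagent left at 5.00 h, the held-back rate constant gave starting material a half-life of 8.60 h at that reagent level, which is longer than the run. At 50.0 h the computed spring flask held 13.0% starting material, 17.5% single product and 57.9% isomer of the product, with 6.24% of its reagent left.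
- For the neighbour with 0.75 M reagent, the rule from noon gives 19.0% starting material; the computed flask held 17.8%.

(The runs are simulated on assumed constants; scatter was added.)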